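**Retrosynthetic overview**
1. Target ⇐ C1‑OH‑directed 1,3‑anti reduction of a C9 ketone ⇐ key C5–O bond: anti opening of a 1α,5α‑epoxy ketone by angelic acid, which installs the angelate, sets C5 and frees the C1‑OH.
2. Epoxide ⇐ C6‑OH‑directed epoxidation of the ring enone; α‑methylene‑γ‑lactone ⇐ Pd cyclocarbonylation of the cis C6‑OH/C7‑ethynyl pair; crotonoyl ⇐ Weinreb amide + (E)‑propenyllithium.
3. Cycloheptadiene core (C6, C7, C10 all‑cis) ⇐ Rh(II) [4+3] (cyclopropanation/Cope) of a 2‑siloxy dienyne with an (E)‑benzoyloxyvinyl diazoacetate.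
4. Ring order: seven‑membered carbocycle → oxirane (transient) → γ‑lactone.

Convention: locants follow the target (C1 = C(OH) bearing the crotonoyl group, C5 = CH–OAng, C6 = CH–O of the lactone, C7, C8, C9 = CHOH, C10 = CHMe); with the ring drawn C6→C7→C8→C9→C10→C1→C5 clockwise, β points to the viewer and α away.
Assumption: Rh2(R‑DOSP)4 is taken to give the enantiomer drawn; if the sense is opposite, the mirror‑image catalyst Rh2(S‑DOSP)4 is used.

**Step 1**
Reactants: 1 3‑(trimethylsilyl)prop‑2‑ynal; 2 diethyl (2‑oxobutyl)phosphonate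
Product: 3 (E)‑7‑(trimethylsilyl)hept‑4‑en‑6‑yn‑3‑one
Conditions: LiCl, i‑Pr2NEt, MeCN, 0 °C to rt
Reagents that add atoms: none
Why: Horner–Wadsworth–Emmons olefination (Masamune–Roush conditions) of the stabilised β‑ketophosphonate gives the (E)‑enone, and the mild amine base leaves the alkynyl C–Si bond intact.

**Step 2**
Reactants: 3 (E)‑7‑(trimethylsilyl)hept‑4‑en‑6‑yn‑3‑one
Product: 4 (2Z,4E)‑3‑(triisopropylsilyloxy)‑7‑(trimethylsilyl)hepta‑2,4‑dien‑6‑yne
Conditions: TIPSOTf, Et3N, CH2Cl2, −78 to 0 °C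
Reagents that add atoms: triisopropylsilyl trifluoromethanesulfonate, CC(C)[Si](C(C)C)(C(C)C)OS(=O)(=O)C(F)(F)F
Why: Soft enolisation/O‑silylation can only occur at the ethyl CH2 (the γ‑position is an alkyne carbon) and gives the Z silyl enol ether (Me cis to OSi) typical of R3SiOTf/Et3N.

**Step 3**
Reactants: 5 ethyl diazoacetate; 6 2‑oxoethyl benzoate
Product: 7 ethyl 4‑(benzoyloxy)‑2‑diazo‑3‑hydroxybutanoate (racemic)
Conditions: DBU (10 mol %), MeCN, rt
Reagents that add atoms: none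
Why: DBU‑catalysed aldol‑type addition of the diazoacetate carbon to the aldehyde; the carbinol centre is racemic and is removed in the next step.

**Step 4**
Reactants: 7 ethyl 4‑(benzoyloxy)‑2‑diazo‑3‑hydroxybutanoate
Product: 8 ethyl (E)‑4‑(benzoyloxy)‑2‑diazobut‑3‑enoate
Conditions: POCl3, Et3N, CH2Cl2, 0 °C to rt
Reagents that add atoms: none
Why: Phosphorylation/elimination (dehydration of a β‑hydroxy‑α‑diazo ester) gives the conjugated vinyl diazoacetate as the thermodynamically preferred (E)‑enol benzoate.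

**Step 5**
Reactants: 4 (2Z,4E)‑3‑(triisopropylsilyloxy)‑7‑(trimethylsilyl)hepta‑2,4‑dien‑6‑yne; 8 ethyl (E)‑4‑(benzoyloxy)‑2‑diazobut‑3‑enoate
Product: 10 ethyl 6α‑(benzoyloxy)‑10α‑methyl‑9‑(triisopropylsilyloxy)‑7α‑[(trimethylsilyl)ethynyl]cyclohepta‑1(5),8‑diene‑1‑carboxylate, via cis‑divinylcyclopropane ester 9 (not isolated)
Conditions: Rh2(R‑DOSP)4 (1 mol %), slow addition of 8, hexanes–PhCF3, −40 °C to rt, then 50 °C
Reagents that add atoms: none
Why: Davies formal [4+3] cycloaddition (tandem cyclopropanation/Cope rearrangement): the Rh vinylcarbenoid cyclopropanates the electron‑rich silyl enol ether C=C with the two alkenyl groups cis, the boat Cope transition state converts the E, E and Z alkene geometries into the all‑cis (α) C6‑O/C7‑alkynyl/C10‑Me triad, and the chiral catalyst fixes the absolute sense.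

**Step 6**
Reactants: 10 cycloheptadiene benzoate
Product: 11 ethyl 7α‑ethynyl‑6α‑hydroxy‑10α‑methyl‑9‑(triisopropylsilyloxy)cyclohepta‑1(5),8‑diene‑1‑carboxylate
Conditions: K2CO3, EtOH, 0 °C to rt
Reagents that add atoms: none
Why: Ethanolysis removes the benzoate (transesterification) and the alkynyl SiMe3 group (protodesilylation) in one operation while the hindered TIPS enol ether and the ethyl ester survive; no stereocentre is touched.

**Step 7**
Reactants: 11 hydroxy enoate
Product: 12 7α‑ethynyl‑6α‑hydroxy‑N‑methoxy‑N,10α‑dimethyl‑9‑(triisopropylsilyloxy)cyclohepta‑1(5),8‑diene‑1‑carboxamide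
Conditions: MeNHOMe·HCl, i‑PrMgCl (excess), THF, −20 to 0 °C
Reagents that add atoms: N,O‑dimethylhydroxylamine hydrochloride, CNOC.Cl
Why: Weinreb amide formation by aminolysis of the ester with the chloromagnesium amide; the OH and alkyne C–H are only deprotonated and return on work‑up.

**Step 8**
Reactants: 12 Weinreb amide
Product: 13 (E)‑1‑[7α‑ethynyl‑6α‑hydroxy‑10α‑methyl‑9‑(triisopropylsilyloxy)cyclohepta‑1(5),8‑dien‑1‑yl]but‑2‑en‑1‑one
Conditions: (E)‑1‑bromopropene, t‑BuLi, Et2O, −78 °C; then 12, THF, −78 °C; aq. NH4Cl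
Reagents that add atoms: (E)‑1‑bromoprop‑1‑ene, C/C=C/Br (converted in the flask into (E)‑prop‑1‑enyllithium, C/C=C/[Li])
Why: Weinreb ketone synthesis: Br/Li exchange retains the E geometry and the chelated tetrahedral intermediate prevents over‑addition, giving the crotonoyl ketone.

**Step 9**
Reactants: 13 hydroxy dienone
Product: 14 1α,5α‑epoxide of 13 [(E)‑1‑(1α,5α‑epoxy‑7α‑ethynyl‑6α‑hydroxy‑10α‑methyl‑9‑(triisopropylsilyloxy)cyclohept‑8‑en‑1‑yl)but‑2‑en‑1‑one]
Conditions: t‑BuOOH, n‑BuLi, THF, −78 to −20 °C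
Reagents that add atoms: tert‑butyl hydroperoxide, CC(C)(C)OO
Why: Hydroxyl‑directed nucleophilic (Weitz–Scheffer‑type) epoxidation: lithium tert‑butyl peroxide held by the C6 oxygen adds to C5 of the ring enone on the α‑face and the enolate closes the oxirane syn to C6‑OH, which sets C1 and places the future C1‑OH oxygen, while the undirected crotonoyl alkene and the silyl enol ether are left alone.

**Step 10**
Reactants: 14 epoxy alkynol
Product: 15 cis‑fused 6α,12‑olide: 1α,5α‑epoxy‑1β‑[(E)‑but‑2‑enoyl]‑10α‑methyl‑9‑(triisopropylsilyloxy)‑8‑ene α‑methylene‑γ‑lactone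
Conditions: PdCl2 (5 mol %), PPh3, SnCl2 (cat.), CO (8 atm), MeCN, 70 °C
Reagents that add atoms: carbon monoxide, [C-]#[O+]
Why: Pd‑catalysed cyclocarbonylation (intramolecular alkoxycarbonylation) of the homopropargylic alcohol: syn insertion of the alkyne into the Pd–CO2R bond and protonolysis give the α‑methylene‑γ‑lactone, cis‑fused because C6‑O and the C7 ethynyl group are already cis.

**Step 11**
Reactants: 15 epoxy lactone; 16 angelic acid
Product: 17 5β‑angeloyloxy‑1α‑hydroxy‑1β‑[(E)‑but‑2‑enoyl]‑10α‑methyl‑9‑(triisopropylsilyloxy)‑8‑ene 6α,12‑olide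
Conditions: 16 (3 equiv), Mg(NTf2)2 (10 mol %), i‑Pr2NEt (0.3 equiv), MeCN, 40 °C
Reagents that add atoms: none
Why: Proposed new method: chelation‑directed anti carboxylate opening of an α,β‑epoxy ketone; Mg(II) binds the ketone and oxirane oxygens in a five‑membered chelate and weakens the distal C5–O bond (C1 is quaternary and α to C=O, so neither SN2 nor SN1 is viable there), and buffered angelate (no acyl activation or nucleophilic amine, so the Z alkene is not isomerised) attacks C5 from the open β‑face with inversion, giving the C5β‑O‑angelate and leaving the C1–O bond as the tertiary α‑OH; the closest known reactions are the Ti(Oi‑Pr)4‑mediated C3‑selective opening of 2,3‑epoxy alcohols by carboxylic acids and Lewis‑acid/carboxylate acidolysis of simple epoxides.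

**Step 12**
Reactants: 17 angelate silyl enol ether
Product: 19 target CNP0149130.1, via 9‑oxo lactone 18 (not isolated)
Conditions: HF·pyridine, MeCN, 0 °C; then Me4NBH(OAc)3, AcOH, −30 to 0 °C
Reagents that add atoms: none
Why: Fluoride cleavage of the silyl enol ether gives the C9 ketone, and Evans–Saksena hydroxyl‑directed reduction delivers hydride intramolecularly from the C1α‑O–B complex to the α‑face of C9, giving the 1,3‑anti (9β) alcohol without touching the lactone, the angelate or the less electrophilic enone.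

**Compound list**
1 | 3‑(trimethylsilyl)prop‑2‑ynal | C[Si](C)(C)C#CC=O | starting material
2 | diethyl (2‑oxobutyl)phosphonate | CCC(=O)CP(=O)(OCC)OCC | starting material
3 | (E)‑7‑(trimethylsilyl)hept‑4‑en‑6‑yn‑3‑one | CCC(=O)/C=C/C#C[Si](C)(C)C | intermediate
4 | (2Z,4E)‑3‑(triisopropylsilyloxy)‑7‑(trimethylsilyl)hepta‑2,4‑dien‑6‑yne | C/C=C(\O[Si](C(C)C)(C(C)C)C(C)C)/C=C/C#C[Si](C)(C)C | intermediate
5 | ethyl diazoacetate | CCOC(=O)C=[N+]=[N-] | starting material
6 | 2‑oxoethyl benzoate (benzoyloxyacetaldehyde) | O=CCOC(=O)c1ccccc1 | starting material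
7 | ethyl 4‑(benzoyloxy)‑2‑diazo‑3‑hydroxybutanoate (racemic) | CCOC(=O)C(=[N+]=[N-])C(O)COC(=O)c1ccccc1 | intermediate
8 | ethyl (E)‑4‑(benzoyloxy)‑2‑diazobut‑3‑enoate | CCOC(=O)C(=[N+]=[N-])/C=C/OC(=O)c1ccccc1 | intermediate
9 | ethyl 1‑[(E)‑2‑(benzoyloxy)ethenyl]‑2‑methyl‑3‑(triisopropylsilyloxy)‑3‑[(E)‑4‑(trimethylsilyl)but‑1‑en‑3‑ynyl]cyclopropane‑1‑carboxylate (the two alkenyl groups cis, methyl trans to both) | CCOC(=O)[C@@]1(/C=C/OC(=O)c2ccccc2)[C@@H](C)[C@]1(O[Si](C(C)C)(C(C)C)C(C)C)/C=C/C#C[Si](C)(C)C | intermediate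
10 | ethyl 6α‑(benzoyloxy)‑10α‑methyl‑9‑(triisopropylsilyloxy)‑7α‑[(trimethylsilyl)ethynyl]cyclohepta‑1(5),8‑diene‑1‑carboxylate | CCOC(=O)C1=C[C@H](OC(=O)c2ccccc2)[C@H](C#C[Si](C)(C)C)C=C(O[Si](C(C)C)(C(C)C)C(C)C)[C@@H]1C | intermediate
11 | ethyl 7α‑ethynyl‑6α‑hydroxy‑10α‑methyl‑9‑(triisopropylsilyloxy)cyclohepta‑1(5),8‑diene‑1‑carboxylate | CCOC(=O)C1=C[C@H](O)[C@H](C#C)C=C(O[Si](C(C)C)(C(C)C)C(C)C)[C@@H]1C | intermediate
12 | Weinreb amide of 11 | CON(C)C(=O)C1=C[C@H](O)[C@H](C#C)C=C(O[Si](C(C)C)(C(C)C)C(C)C)[C@@H]1C | intermediate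
13 | (E)‑crotonoyl dienone, 6α‑OH, 7α‑ethynyl, 10α‑Me | C/C=C/C(=O)C1=C[C@H](O)[C@H](C#C)C=C(O[Si](C(C)C)(C(C)C)C(C)C)[C@@H]1C | intermediate
14 | 1α,5α‑epoxide of 13 | C/C=C/C(=O)[C@@]12O[C@@H]1[C@H](O)[C@H](C#C)C=C(O[Si](C(C)C)(C(C)C)C(C)C)[C@@H]2C | intermediate
15 | 1α,5α‑epoxy cis‑fused α‑methylene‑γ‑lactone (6α,12‑olide), 9‑TIPS enol ether | C=C1C(=O)O[C@@H]2[C@H]1C=C(O[Si](C(C)C)(C(C)C)C(C)C)[C@H](C)[C@]3(C(=O)/C=C/C)O[C@H]23 | intermediate
16 | angelic acid, (Z)‑2‑methylbut‑2‑enoic acid | C/C=C(/C)C(=O)O | starting material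
17 | 5β‑angeloyloxy‑1α‑hydroxy lactone, 9‑TIPS enol ether | C=C1C(=O)O[C@@H]2[C@H]1C=C(O[Si](C(C)C)(C(C)C)C(C)C)[C@H](C)[C@@](O)(C(=O)/C=C/C)[C@H]2OC(=O)/C(C)=C\C | intermediate
18 | 9‑oxo analogue of the target | C=C1C(=O)O[C@@H]2[C@H]1CC(=O)[C@H](C)[C@@](O)(C(=O)/C=C/C)[C@H]2OC(=O)/C(C)=C\C | intermediate
19 | CNP0149130.1: 5β‑angeloyloxy‑1α,9β‑dihydroxy‑10α‑methyl‑1β‑[(E)‑but‑2‑enoyl] cis‑6α,12‑olide, (1S,5S,6R,7S,9R,10S) in the locants used here | C=C1C(=O)O[C@@H]2[C@H]1C[C@@H](O)[C@H](C)[C@@](O)(C(=O)/C=C/C)[C@H]2OC(=O)/C(C)=C\C | target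

**Totals**
Total steps: 12. Longest linear sequence: 10 (steps 1, 2, 5–12); steps 3 and 4 form the side branch.

**Three steps most likely to fail**

Step 5 ([4+3]). The reaction type is established, but this benzoyloxy‑substituted vinylcarbenoid and the trisubstituted siloxy dienyne are untested in it. Possible failures are attack at the wrong site, [3+2] annulation, a trans‑divinylcyclopropane that does not rearrange, or low ee. Fallback, setting out from 4 (with 5 and 6) and returning at 10: build the cis‑divinylcyclopropane stepwise by known chemistry. Cu(I)/bis(oxazoline)‑catalysed cyclopropanation of the silyl enol ether C=C of 4 with ethyl diazoacetate 5 gives the siloxycyclopropane ester F1. Its ester enolate (LDA, THF, −78 °C) adds to aldehyde 6 trans to the siloxy group to give the hydroxy ester F2. Dehydration (MsCl, Et3N, then DBU) forms the (E)‑enol benzoate, which is 9, and this rearranges on warming to 10.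

Step 10 (cyclocarbonylation). The Lewis‑acidic Pd/Sn system at 70 °C may open the epoxy ketone or cleave the silyl enol ether. Fallback, from 14 back to 15: Mo(CO)3(CNt‑Bu)3‑catalysed hydrostannation with Bu3SnH gives the internal vinylstannane F3. Iodine converts it into the 2‑iodoalkene F4. Pd(PPh3)4, CO (1 atm), K2CO3, THF, 50 °C then closes the α‑methylene lactone by carbonylative lactonisation to give 15.

Step 11 (proposed new step). SN2 attack at C5 is hindered by the quaternary C1 and by C6, and a Lewis acid can instead trigger a 1,2‑acyl shift of the epoxy ketone or angelate‑to‑tiglate isomerisation. Fallback by known chemistry, from 15, returning at 18: aqueous HClO4 in THF hydrolyses the oxirane (water attacks C5 anti) and the silyl enol ether to give the keto diol F5. Yamaguchi esterification of its only secondary hydroxyl with 16 (2,4,6‑trichlorobenzoyl chloride, Et3N, toluene, 80 °C) gives 18, which is reduced as in the second half of step 12.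

**Further compounds**
F1 | step 5 | ethyl 2‑methyl‑3‑(triisopropylsilyloxy)‑3‑[(E)‑4‑(trimethylsilyl)but‑1‑en‑3‑ynyl]cyclopropane‑1‑carboxylate (Me cis to OSi; ester epimers) | CCOC(=O)C1[C@@H](C)[C@]1(O[Si](C(C)C)(C(C)C)C(C)C)/C=C/C#C[Si](C)(C)C
F2 | step 5 | ethyl 1‑[2‑(benzoyloxy)‑1‑hydroxyethyl]‑2‑methyl‑3‑(triisopropylsilyloxy)‑3‑[(E)‑4‑(trimethylsilyl)but‑1‑en‑3‑ynyl]cyclopropane‑1‑carboxylate (hydroxyalkyl trans to OSi; carbinol epimers) | CCOC(=O)[C@@]1(C(O)COC(=O)c2ccccc2)[C@@H](C)[C@]1(O[Si](C(C)C)(C(C)C)C(C)C)/C=C/C#C[Si](C)(C)C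
F3 | step 10 | 14 with the ethynyl group replaced by 1‑(tributylstannyl)ethenyl | C/C=C/C(=O)[C@@]12O[C@@H]1[C@H](O)[C@H](C(=C)[Sn](CCCC)(CCCC)CCCC)C=C(O[Si](C(C)C)(C(C)C)C(C)C)[C@@H]2C
F4 | step 10 | 14 with the ethynyl group replaced by 1‑iodoethenyl | C/C=C/C(=O)[C@@]12O[C@@H]1[C@H](O)[C@H](C(I)=C)C=C(O[Si](C(C)C)(C(C)C)C(C)C)[C@@H]2C
F5 | step 11 | 1α,5β‑dihydroxy‑9‑oxo lactone (18 without the angeloyl group) | C=C1C(=O)O[C@@H]2[C@H]1CC(=O)[C@H](C)[C@@](O)(C(=O)/C=C/C)[C@H]2O
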